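**Strategy.** The target is an all-ether phlorotannin octamer. Ring H is a phloroglucinol whose carbon H1, carrying the O4 oxygen of ring G, lies between the hydroxylated carbons H2 and H6, with the third hydroxyl at H4; this 1,3,5-oxygen pattern is that of a malonate acylating a 3-oxoglutarate twice. The key step therefore builds ring H in one operation, forming H2–H3 and H5–H6, from the heptameric aryloxymalonate 23 (rings A–G as seventeen methyl ethers, malonate on O-G4) and dimethyl 3-oxoglutarate. Heptamer 21 is grown ring by ring from 3,5-dimethoxyphenol by alternating Ullmann coupling with bromobenzaldehydes and Dakin oxidation, each formyl group serving first as activator and then as latent phenol.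

Key step: step 14

Remark on labels: ring A is the 3,5-dimethoxyphenoxy end. In rings B, D and F, carbon 1 bears the oxygen to the preceding ring, carbon 2 the oxygen to the following ring, carbon 3 is CH and carbons 4–6 bear OMe. In rings C, E and G, carbon 1 bears the oxygen to the preceding ring, carbons 2 and 6 bear OMe and carbon 4 bears the oxygen to the following ring. Ring H is numbered from H1, the carbon bonded to O-G4.

Remark on structures: 23 and 26 map atom for atom onto the target (seventeen OMe in rings A–G for seventeen of the twenty OH; ring H oxygens at H2, H4, H6). The target has no stereocentre, so no step sets or endangers configuration.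

Assumption: compounds 1, 2, 6, 22 and 24 are purchased.

**Step 1**
Reactants: 1 3,5-dimethoxyphenol; 2 2-bromo-3,4,5-trimethoxybenzaldehyde
Product: 3 dimer aldehyde 2-(3,5-dimethoxyphenoxy)-3,4,5-trimethoxybenzaldehyde
Conditions: CuI (10 mol %), picolinic acid (20 mol %), K3PO4, DMSO, 90 °C
Reagents that add atoms: none
Why: Ullmann diaryl ether synthesis in which the ortho-formyl group of 2 activates the C–Br bond toward the unhindered phenoxide of 1, a coupling type established for bromobenzaldehydes whose bromine lies between a formyl and a methoxy group.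

**Step 2**
Reactants: 3 dimer aldehyde
Product: 5 dimer phenol 2-(3,5-dimethoxyphenoxy)-3,4,5-trimethoxyphenol, via dimer formate 4 (not isolated)
Conditions: mCPBA, CH2Cl2, 0 °C to rt; aq. Na2S2O3 wash; then K2CO3 (cat.), MeOH, rt
Reagents that add atoms: mCPBA (3-chloroperoxybenzoic acid), OOC(=O)c1cccc(Cl)c1
Why: Dakin-type Baeyer–Villiger oxidation in which the electron-rich ring B (oxygen ortho and para to the formyl carbon) migrates in the Criegee adduct to give the aryl formate, whose methanolysis frees the B2 phenol.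

**Step 3**
Reactants: 5 dimer phenol; 6 4-bromo-3,5-dimethoxybenzaldehyde
Product: 7 trimer aldehyde 4-[2-(3,5-dimethoxyphenoxy)-3,4,5-trimethoxyphenoxy]-3,5-dimethoxybenzaldehyde
Conditions: CuI (10 mol %), picolinic acid (20 mol %), K3PO4, DMSO, 100 °C
Reagents that add atoms: none
Why: Ullmann diaryl ether synthesis in which the para-formyl group of 6 activates the bromide, the two flanking methoxy groups being tolerated as in classical Ullmann couplings of 2-bromo-1,3-dimethoxyarenes and by the picolinate-ligated CuI catalyst, which suits ortho-substituted partners.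

**Step 4**
Reactants: 7 trimer aldehyde
Product: 9 trimer phenol 4-[2-(3,5-dimethoxyphenoxy)-3,4,5-trimethoxyphenoxy]-3,5-dimethoxyphenol, via trimer formate 8 (not isolated)
Conditions: mCPBA, CH2Cl2, 0 °C to rt; aq. Na2S2O3 wash; then K2CO3 (cat.), MeOH, rt
Reagents that add atoms: mCPBA (3-chloroperoxybenzoic acid), OOC(=O)c1cccc(Cl)c1
Why: Dakin-type Baeyer–Villiger oxidation in which the para-aryloxy ring C migrates, as in the conversion of 3,4,5-trimethoxybenzaldehyde into its phenol, and the formate is methanolysed to the C4 phenol.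

**Step 5**
Reactants: 9 trimer phenol; 2 2-bromo-3,4,5-trimethoxybenzaldehyde
Product: 10 tetramer aldehyde A–B–C–D (CHO at D2)
Conditions: CuI (10 mol %), picolinic acid (20 mol %), K3PO4, DMSO, 90 °C
Reagents that add atoms: none
Why: Ullmann diaryl ether synthesis as in step 1, the C4 phenol of 9 being flanked only by hydrogens and the bromide of 2 activated by its ortho-formyl group.

**Step 6**
Reactants: 10 tetramer aldehyde
Product: 12 tetramer phenol A–B–C–D (free OH at D2), via tetramer formate 11 (not isolated)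
Conditions: mCPBA, CH2Cl2, 0 °C to rt; aq. Na2S2O3 wash; then K2CO3 (cat.), MeOH, rt
Reagents that add atoms: mCPBA (3-chloroperoxybenzoic acid), OOC(=O)c1cccc(Cl)c1
Why: Dakin-type Baeyer–Villiger oxidation as in step 2, ring D carrying the same ortho-aryloxy and para-methoxy donors that favour aryl migration.

**Step 7**
Reactants: 12 tetramer phenol; 6 4-bromo-3,5-dimethoxybenzaldehyde
Product: 13 pentamer aldehyde A–B–C–D–E (CHO at E4)
Conditions: CuI (10 mol %), picolinic acid (20 mol %), K3PO4, DMSO, 100 °C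
Reagents that add atoms: none
Why: Ullmann diaryl ether synthesis as in step 3, with the para-formyl group of 6 again activating the bromide toward the D2 phenoxide.

**Step 8**
Reactants: 13 pentamer aldehyde
Product: 15 pentamer phenol A–B–C–D–E (free OH at E4), via pentamer formate 14 (not isolated)
Conditions: mCPBA, CH2Cl2, 0 °C to rt; aq. Na2S2O3 wash; then K2CO3 (cat.), MeOH, rt
Reagents that add atoms: mCPBA (3-chloroperoxybenzoic acid), OOC(=O)c1cccc(Cl)c1
Why: Dakin-type Baeyer–Villiger oxidation as in step 4, the para-aryloxy ring E migrating and the formate being methanolysed.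

**Step 9**
Reactants: 15 pentamer phenol; 2 2-bromo-3,4,5-trimethoxybenzaldehyde
Product: 16 hexamer aldehyde A–B–C–D–E–F (CHO at F2)
Conditions: CuI (10 mol %), picolinic acid (20 mol %), K3PO4, DMSO, 90 °C
Reagents that add atoms: none
Why: Ullmann diaryl ether synthesis as in steps 1 and 5, between the unhindered E4 phenoxide and the ortho-formyl-activated bromide.

**Step 10**
Reactants: 16 hexamer aldehyde
Product: 18 hexamer phenol A–B–C–D–E–F (free OH at F2), via hexamer formate 17 (not isolated)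
Conditions: mCPBA, CH2Cl2, 0 °C to rt; aq. Na2S2O3 wash; then K2CO3 (cat.), MeOH, rt
Reagents that add atoms: mCPBA (3-chloroperoxybenzoic acid), OOC(=O)c1cccc(Cl)c1
Why: Dakin-type Baeyer–Villiger oxidation as in steps 2 and 6, with ring F as the migrating electron-rich aryl group.

**Step 11**
Reactants: 18 hexamer phenol; 6 4-bromo-3,5-dimethoxybenzaldehyde
Product: 19 heptamer aldehyde A–B–C–D–E–F–G (CHO at G4)
Conditions: CuI (10 mol %), picolinic acid (20 mol %), K3PO4, DMSO, 100 °C
Reagents that add atoms: none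
Why: Ullmann diaryl ether synthesis as in steps 3 and 7, the para-formyl group of 6 activating the bromide toward the F2 phenoxide.

**Step 12**
Reactants: 19 heptamer aldehyde
Product: 21 heptamer phenol A–B–C–D–E–F–G (free OH at G4), via heptamer formate 20 (not isolated)
Conditions: mCPBA, CH2Cl2, 0 °C to rt; aq. Na2S2O3 wash; then K2CO3 (cat.), MeOH, rt
Reagents that add atoms: mCPBA (3-chloroperoxybenzoic acid), OOC(=O)c1cccc(Cl)c1
Why: Dakin-type Baeyer–Villiger oxidation as in steps 4 and 8, which should free exactly the G4 phenol needed next without any protecting group.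

**Step 13**
Reactants: 21 heptamer phenol; 22 dimethyl chloromalonate
Product: 23 dimethyl 2-(heptamer A–G-oxy)malonate (bonded through O-G4)
Conditions: K2CO3, acetone, reflux
Reagents that add atoms: none
Why: Williamson ether synthesis (SN2 of the unhindered G4 phenoxide at the doubly activated chloromalonate carbon), the standard preparation of aryloxymalonates, with chloride preferred to bromide to suppress halogen transfer to the electron-rich phenoxide.

**Step 14**
Reactants: 23 dimethyl 2-(heptamer A–G-oxy)malonate; 24 dimethyl 3-oxoglutarate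
Product: 26 octamer diester (ring H 2,4,6-trihydroxy-3,5-bis(methoxycarbonyl)phenyl on O-G4), via acyclic Claisen adduct 25 (not isolated)
Conditions: 24 (2 equiv, slow addition), NaOMe (4 equiv), MeOH, reflux; then toluene, 110 °C, MeOH distilled off; aq. HCl
Reagents that add atoms: none
Why: Proposed new method: methoxide forms the enolate of 24, which C-acylates with one ester group of 23 (intermolecular Claisen, giving 25), after which the second α-carbon of the oxoglutarate unit attacks the remaining malonate ester in a 6-exo-trig Dieckmann closure of ring H and the cyclohexane-1,3,5-trione enolises to the phloroglucinol, held as its sodium phenolate. The closest known reactions are the alkoxide condensation of simple malonic esters with acetonedicarboxylic esters to phloroglucinol dicarboxylates and the NaOMe condensation of aryloxymalonates with amidines to 5-aryloxypyrimidine-4,6-diols, which shows both ester groups of an aryloxymalonate accepting a 1,3-dinucleophile; a carbon,carbon-dinucleophile has not been shown on this substrate class. The malonate CH becomes H1 (still bearing O-G4), its ester carbons become H2 and H6, the oxoglutarate methylenes H3 and H5 and the ketone carbon H4; no stereocentre is created and the labile centres of 25 vanish on aromatisation. The step needs C- over O-acylation in the closure and cross- over self-condensation of 24: every acylation is reversible under methoxide with matching methyl esters, a pyranone from O-acylation is reopened by methoxide whereas the phloroglucinol phenolate is a sink, the hydrogen kept on the malonate carbon of 23 is what allows that aromatisation, the α-aryloxy group raises the electrophilicity of both ester carbonyls, and 24 is fed slowly in excess while methanol is removed. Nothing else in 23 reacts with methoxide, since rings A–G carry only methyl and diaryl ethers.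

**Step 15**
Reactants: 26 octamer diester
Product: 29 octamer triol (ring H 2,4,6-trihydroxyphenyl; rings A–G as seventeen methyl ethers), via octamer diacid 27 (not isolated), via octamer monoacid 28 (not isolated)
Conditions: KOH, MeOH–H2O (degassed), 70 °C, argon; then aq. HCl to pH 1, 60 °C
Reagents that add atoms: none
Why: Saponification followed by decarboxylation of a 2,4,6-trihydroxyisophthalic acid, which should lose both CO2 units readily through its β-keto acid tautomers once protonated, while methyl and diaryl ethers are inert to aqueous base and dilute acid.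

**Step 16**
Reactants: 29 octamer triol
Product: 30 CNP0319661.0 (target)
Conditions: BBr3 (excess), CH2Cl2, −78 °C to rt, argon; then H2O, 0 °C
Reagents that add atoms: none
Why: Lewis acid-mediated aryl methyl ether cleavage (BBr3 demethylation), in which each complexed methoxy group loses its methyl to bromide, whereas the diaryl ether links offer no alkyl carbon for attack and should survive.

**Compound list**

1 | 3,5-dimethoxyphenol (ring A) | COc1cc(O)cc(OC)c1 | starting material
2 | 2-bromo-3,4,5-trimethoxybenzaldehyde (source of rings B, D, F) | COc1cc(C=O)c(Br)c(OC)c1OC | starting material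
3 | dimer aldehyde A–B: 2-(3,5-dimethoxyphenoxy)-3,4,5-trimethoxybenzaldehyde (CHO at B2) | COc1cc(OC)cc(Oc2c(C=O)cc(OC)c(OC)c2OC)c1 | intermediate
4 | dimer formate A–B: 2-(3,5-dimethoxyphenoxy)-3,4,5-trimethoxyphenyl formate (not isolated) | COc1cc(OC)cc(Oc2c(OC=O)cc(OC)c(OC)c2OC)c1 | intermediate
5 | dimer phenol A–B: 2-(3,5-dimethoxyphenoxy)-3,4,5-trimethoxyphenol (free OH at B2) | COc1cc(OC)cc(Oc2c(O)cc(OC)c(OC)c2OC)c1 | intermediate
6 | 4-bromo-3,5-dimethoxybenzaldehyde (source of rings C, E, G) | COc1cc(C=O)cc(OC)c1Br | starting material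
7 | trimer aldehyde A–B–C: 4-[2-(3,5-dimethoxyphenoxy)-3,4,5-trimethoxyphenoxy]-3,5-dimethoxybenzaldehyde (CHO at C4) | COc1cc(OC)cc(Oc2c(Oc3c(OC)cc(C=O)cc3OC)cc(OC)c(OC)c2OC)c1 | intermediate
8 | trimer formate A–B–C: formate ester of 9 at O-C4 (not isolated) | COc1cc(OC)cc(Oc2c(Oc3c(OC)cc(OC=O)cc3OC)cc(OC)c(OC)c2OC)c1 | intermediate
9 | trimer phenol A–B–C: 4-[2-(3,5-dimethoxyphenoxy)-3,4,5-trimethoxyphenoxy]-3,5-dimethoxyphenol (free OH at C4) | COc1cc(OC)cc(Oc2c(Oc3c(OC)cc(O)cc3OC)cc(OC)c(OC)c2OC)c1 | intermediate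
10 | tetramer aldehyde A–B–C–D: 9 with O-C4 bonded to D1 of a 2-formyl-4,5,6-trimethoxyphenyl ring (CHO at D2) | COc1cc(OC)cc(Oc2c(Oc3c(OC)cc(Oc4c(C=O)cc(OC)c(OC)c4OC)cc3OC)cc(OC)c(OC)c2OC)c1 | intermediate
11 | tetramer formate: formate ester of 12 at O-D2 (not isolated) | COc1cc(OC)cc(Oc2c(Oc3c(OC)cc(Oc4c(OC=O)cc(OC)c(OC)c4OC)cc3OC)cc(OC)c(OC)c2OC)c1 | intermediate
12 | tetramer phenol A–B–C–D (free OH at D2) | COc1cc(OC)cc(Oc2c(Oc3c(OC)cc(Oc4c(O)cc(OC)c(OC)c4OC)cc3OC)cc(OC)c(OC)c2OC)c1 | intermediate
13 | pentamer aldehyde A–E: 12 with O-D2 bonded to E1 of a 4-formyl-2,6-dimethoxyphenyl ring (CHO at E4) | COc1cc(OC)cc(Oc2c(Oc3c(OC)cc(Oc4c(Oc5c(OC)cc(C=O)cc5OC)cc(OC)c(OC)c4OC)cc3OC)cc(OC)c(OC)c2OC)c1 | intermediate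
14 | pentamer formate: formate ester of 15 at O-E4 (not isolated) | COc1cc(OC)cc(Oc2c(Oc3c(OC)cc(Oc4c(Oc5c(OC)cc(OC=O)cc5OC)cc(OC)c(OC)c4OC)cc3OC)cc(OC)c(OC)c2OC)c1 | intermediate
15 | pentamer phenol A–E (free OH at E4) | COc1cc(OC)cc(Oc2c(Oc3c(OC)cc(Oc4c(Oc5c(OC)cc(O)cc5OC)cc(OC)c(OC)c4OC)cc3OC)cc(OC)c(OC)c2OC)c1 | intermediate
16 | hexamer aldehyde A–F: 15 with O-E4 bonded to F1 of a 2-formyl-4,5,6-trimethoxyphenyl ring (CHO at F2) | COc1cc(OC)cc(Oc2c(Oc3c(OC)cc(Oc4c(Oc5c(OC)cc(Oc6c(C=O)cc(OC)c(OC)c6OC)cc5OC)cc(OC)c(OC)c4OC)cc3OC)cc(OC)c(OC)c2OC)c1 | intermediate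
17 | hexamer formate: formate ester of 18 at O-F2 (not isolated) | COc1cc(OC)cc(Oc2c(Oc3c(OC)cc(Oc4c(Oc5c(OC)cc(Oc6c(OC=O)cc(OC)c(OC)c6OC)cc5OC)cc(OC)c(OC)c4OC)cc3OC)cc(OC)c(OC)c2OC)c1 | intermediate
18 | hexamer phenol A–F (free OH at F2) | COc1cc(OC)cc(Oc2c(Oc3c(OC)cc(Oc4c(Oc5c(OC)cc(Oc6c(O)cc(OC)c(OC)c6OC)cc5OC)cc(OC)c(OC)c4OC)cc3OC)cc(OC)c(OC)c2OC)c1 | intermediate
19 | heptamer aldehyde A–G: 18 with O-F2 bonded to G1 of a 4-formyl-2,6-dimethoxyphenyl ring (CHO at G4) | COc1cc(OC)cc(Oc2c(Oc3c(OC)cc(Oc4c(Oc5c(OC)cc(Oc6c(Oc7c(OC)cc(C=O)cc7OC)cc(OC)c(OC)c6OC)cc5OC)cc(OC)c(OC)c4OC)cc3OC)cc(OC)c(OC)c2OC)c1 | intermediate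
20 | heptamer formate: formate ester of 21 at O-G4 (not isolated) | COc1cc(OC)cc(Oc2c(Oc3c(OC)cc(Oc4c(Oc5c(OC)cc(Oc6c(Oc7c(OC)cc(OC=O)cc7OC)cc(OC)c(OC)c6OC)cc5OC)cc(OC)c(OC)c4OC)cc3OC)cc(OC)c(OC)c2OC)c1 | intermediate
21 | heptamer phenol A–G (free OH at G4; seventeen OMe) | COc1cc(OC)cc(Oc2c(Oc3c(OC)cc(Oc4c(Oc5c(OC)cc(Oc6c(Oc7c(OC)cc(O)cc7OC)cc(OC)c(OC)c6OC)cc5OC)cc(OC)c(OC)c4OC)cc3OC)cc(OC)c(OC)c2OC)c1 | intermediate
22 | dimethyl chloromalonate (dimethyl 2-chloropropanedioate) | COC(=O)C(Cl)C(=O)OC | starting material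
23 | dimethyl 2-(heptamer A–G-oxy)malonate, bonded through O-G4 | COc1cc(OC)cc(Oc2c(Oc3c(OC)cc(Oc4c(Oc5c(OC)cc(Oc6c(Oc7c(OC)cc(OC(C(=O)OC)C(=O)OC)cc7OC)cc(OC)c(OC)c6OC)cc5OC)cc(OC)c(OC)c4OC)cc3OC)cc(OC)c(OC)c2OC)c1 | intermediate
24 | dimethyl 3-oxoglutarate (dimethyl 3-oxopentanedioate) | COC(=O)CC(=O)CC(=O)OC | starting material
25 | acyclic Claisen adduct: dimethyl 2-(heptamer A–G-oxy)-4-(methoxycarbonyl)-3,5-dioxoheptanedioate (labile stereocentres and enol tautomers; not isolated) | COc1cc(OC)cc(Oc2c(Oc3c(OC)cc(Oc4c(Oc5c(OC)cc(Oc6c(Oc7c(OC)cc(OC(C(=O)OC)C(=O)C(C(=O)OC)C(=O)CC(=O)OC)cc7OC)cc(OC)c(OC)c6OC)cc5OC)cc(OC)c(OC)c4OC)cc3OC)cc(OC)c(OC)c2OC)c1 | intermediate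
26 | octamer diester: ring H 2,4,6-trihydroxy-3,5-bis(methoxycarbonyl)phenyl on O-G4 | COc1cc(OC)cc(Oc2c(Oc3c(OC)cc(Oc4c(Oc5c(OC)cc(Oc6c(Oc7c(OC)cc(Oc8c(O)c(C(=O)OC)c(O)c(C(=O)OC)c8O)cc7OC)cc(OC)c(OC)c6OC)cc5OC)cc(OC)c(OC)c4OC)cc3OC)cc(OC)c(OC)c2OC)c1 | intermediate
27 | octamer diacid: ring H 3,5-dicarboxy-2,4,6-trihydroxyphenyl (not isolated) | COc1cc(OC)cc(Oc2c(Oc3c(OC)cc(Oc4c(Oc5c(OC)cc(Oc6c(Oc7c(OC)cc(Oc8c(O)c(C(=O)O)c(O)c(C(=O)O)c8O)cc7OC)cc(OC)c(OC)c6OC)cc5OC)cc(OC)c(OC)c4OC)cc3OC)cc(OC)c(OC)c2OC)c1 | intermediate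
28 | octamer monoacid: ring H 3-carboxy-2,4,6-trihydroxyphenyl (not isolated) | COc1cc(OC)cc(Oc2c(Oc3c(OC)cc(Oc4c(Oc5c(OC)cc(Oc6c(Oc7c(OC)cc(Oc8c(O)c(C(=O)O)c(O)cc8O)cc7OC)cc(OC)c(OC)c6OC)cc5OC)cc(OC)c(OC)c4OC)cc3OC)cc(OC)c(OC)c2OC)c1 | intermediate
29 | octamer triol: ring H 2,4,6-trihydroxyphenyl on O-G4, rings A–G as seventeen methyl ethers | COc1cc(OC)cc(Oc2c(Oc3c(OC)cc(Oc4c(Oc5c(OC)cc(Oc6c(Oc7c(OC)cc(Oc8c(O)cc(O)cc8O)cc7OC)cc(OC)c(OC)c6OC)cc5OC)cc(OC)c(OC)c4OC)cc3OC)cc(OC)c(OC)c2OC)c1 | intermediate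
30 | CNP0319661.0, octamer with twenty free hydroxyls | Oc1cc(O)cc(Oc2c(Oc3c(O)cc(Oc4c(Oc5c(O)cc(Oc6c(Oc7c(O)cc(Oc8c(O)cc(O)cc8O)cc7O)cc(O)c(O)c6O)cc5O)cc(O)c(O)c4O)cc3O)cc(O)c(O)c2O)c1 | target

**Step count.** Total: 16 steps. Longest linear sequence: 16 steps (1 to 30); the route is fully linear and has no separate building-block branch.

**Steps most likely to fail**

Step 14 (key step, proposed new method). The cross-condensation may not take place: 24 may condense with itself faster than with the malonate, 23 may rest as its unreactive sodium enolate, or the closure may run through oxygen to a pyranone. The fallback uses known chemistry only, sets out from heptamer phenol 21 and replaces ring construction by one more turn of the coupling–oxidation cycle already used six times. Ullmann coupling of 21 with 6 (CuI, picolinic acid, K3PO4, DMSO, 100 °C) should give octamer aldehyde F1. Dakin oxidation (mCPBA, CH2Cl2; then K2CO3, MeOH) should pass through octamer formate F2 to octamer phenol F3, whose ring H is a 4-hydroxy-2,6-dimethoxyphenoxy unit. BBr3 cleavage of its nineteen methyl ethers (CH2Cl2, −78 °C to rt) then comes back to the route at target 30.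

Step 16. Cleavage of seventeen ethers may stall at partly methylated stages, and the liberated pyrogallol-type rings B, D and F may oxidise in air during isolation. The fallback sets out from 29 and changes the isolation strategy to capture, purification and release. The BBr3 reaction is quenched hydrolytically and evaporated, and the crude polyphenol is acetylated at once (Ac2O, pyridine, rt) to eicosaacetate F4, a stable compound that can be chromatographed free of under-cleaved material. Acid-catalysed methanolysis (HCl, MeOH, argon, 50 °C) then releases the polyphenol and comes back to the route at 30.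

Step 11. Substitution at the bromide flanked by two methoxy groups may become too slow on the large hexamer phenol, so that hydrodebromination of 6 and slow degradation of the aldehyde take over. The fallback sets out from 18 and 6 and moves the bond formation from CuI-mediated substitution to a palladium-catalysed Buchwald–Hartwig C–O coupling (Pd(OAc)2, 2-di-tert-butylphosphino-2',4',6'-triisopropylbiphenyl, K3PO4, toluene, 100 °C). There, oxidative addition of zerovalent palladium into the electron-poor bromide is easy and flanking substituents speed up the C–O reductive elimination. It should give heptamer aldehyde 19 directly and comes back to the route there.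

**Further compounds**

F1 | step 14 | octamer aldehyde: 21 with O-G4 bonded to H1 of a 4-formyl-2,6-dimethoxyphenyl ring | COc1cc(OC)cc(Oc2c(Oc3c(OC)cc(Oc4c(Oc5c(OC)cc(Oc6c(Oc7c(OC)cc(Oc8c(OC)cc(C=O)cc8OC)cc7OC)cc(OC)c(OC)c6OC)cc5OC)cc(OC)c(OC)c4OC)cc3OC)cc(OC)c(OC)c2OC)c1
F2 | step 14 | octamer formate: formate ester of F3 at O-H4 | COc1cc(OC)cc(Oc2c(Oc3c(OC)cc(Oc4c(Oc5c(OC)cc(Oc6c(Oc7c(OC)cc(Oc8c(OC)cc(OC=O)cc8OC)cc7OC)cc(OC)c(OC)c6OC)cc5OC)cc(OC)c(OC)c4OC)cc3OC)cc(OC)c(OC)c2OC)c1
F3 | step 14 | octamer phenol: ring H 4-hydroxy-2,6-dimethoxyphenyl on O-G4, nineteen methyl ethers | COc1cc(OC)cc(Oc2c(Oc3c(OC)cc(Oc4c(Oc5c(OC)cc(Oc6c(Oc7c(OC)cc(Oc8c(OC)cc(O)cc8OC)cc7OC)cc(OC)c(OC)c6OC)cc5OC)cc(OC)c(OC)c4OC)cc3OC)cc(OC)c(OC)c2OC)c1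
F4 | step 16 | eicosaacetate of 30 (all twenty hydroxyls as acetates) | CC(=O)Oc1cc(OC(C)=O)cc(Oc2c(Oc3c(OC(C)=O)cc(Oc4c(Oc5c(OC(C)=O)cc(Oc6c(Oc7c(OC(C)=O)cc(Oc8c(OC(C)=O)cc(OC(C)=O)cc8OC(C)=O)cc7OC(C)=O)cc(OC(C)=O)c(OC(C)=O)c6OC(C)=O)cc5OC(C)=O)cc(OC(C)=O)c(OC(C)=O)c4OC(C)=O)cc3OC(C)=O)cc(OC(C)=O)c(OC(C)=O)c2OC(C)=O)c1
F0 | step 11 | none | none
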